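**Plan**

Ring A is the ε-ring with the 3-methylbut-2-enyl group (C1–C6), ring B the ε-ring with the (E)-4-hydroxy-3-methylbut-2-enyl group (C1'–C6'); carotenoid numbering throughout.
- Retrosynthesis cuts C11=C12 and C11'=C12' first (two Wittig reactions, C20 + C10 + C20), then the ring–chain bonds C6–C7 and C6'–C7', then the side-chain C=C bonds back to one aldehyde, 6.
- Enabling feature: in each ring, C6 (C6') is the γ-carbon of the allyl unit C4–C5(CH3)=C6 of a cyclohex-2-enyl C4 ester, because the ring double bond C4=C5 lies β,γ to the chain. An anti-SN2' attack of a (1E,3E)-dienyl copper reagent (C7–C11) therefore forms C6–C7, places the ε double bond and sets C6 in one event; the picolinoxy activating group leaves in the same step.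
- Forward: no ring is formed (both rings come from 2,4,4-trimethylcyclohex-2-enone). One dienyl Grignard reagent (step 8) serves both ring + C5 unions (steps 9 and 16); then ring A C20 salt + C10 dial (step 18), ring B C20 salt (step 19), desilylation last.
- Stereochemistry: C2/C2' from one Cu-catalysed asymmetric conjugate addition (step 2); the C4 carbinol cis to the side chain from Luche reduction. It is esterified with retention for ring B (anti attack gives trans-2',6') and with Mitsunobu inversion for ring A (gives cis-2,6).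
- Alkene geometry: E from a stabilised ylide, syn-hydrozirconation, the (E)-enynol, the all-E dial, and thermal equilibration after each polyene Wittig step.

Key step: step 16

Assumption: compounds 1, 3, 7, 12, 21 and 30 are taken as purchasable, and the phosphoramidite antipode in step 2 is the one expected from the usual facial preference with 4,4-dialkylcyclohexadienones (its mirror image is used if the sense proves opposite).

**Route**

Step 1
Reactants: 1 2,4,4-trimethylcyclohex-2-en-1-one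
Product: 2 2,4,4-trimethylcyclohexa-2,5-dien-1-one
Conditions: DDQ (1.3 equiv), TsOH (cat.), 1,4-dioxane, reflux
Reagents that add atoms: none
Why: DDQ dehydrogenation of a 4,4-disubstituted cyclohexenone through its cross-conjugated dienol is a standard entry to cyclohexa-2,5-dienones, and the quaternary C4 blocks aromatisation.

Step 2
Reactants: 2 2,4,4-trimethylcyclohexa-2,5-dien-1-one; 3 (1,3-dioxolan-2-ylmethyl)magnesium bromide
Product: 6 2-[(1S)-2,2,4-trimethyl-5-oxocyclohex-3-en-1-yl]acetaldehyde, via bis(1,3-dioxolan-2-ylmethyl)zinc 4 (not isolated), via dioxolane ketone 5 (not isolated)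
Conditions: 3 (2.4 equiv), ZnCl2 (1.2 equiv), THF/1,4-dioxane, 0 °C to rt, magnesium salts filtered off; then 2, Cu(OTf)2 (2 mol%), (R)-binaphthyl-2,2'-diyl N,N-bis[(S)-1-phenylethyl]phosphoramidite (4 mol%), toluene, −30 °C; then 2 M HCl, THF, rt
Reagents that add atoms: water, O
Why: Cu/phosphoramidite-catalysed asymmetric conjugate addition of a dialkylzinc, a reaction type established for 4,4-dialkylcyclohexa-2,5-dienones, should deliver the masked acetaldehyde unit to the unsubstituted enone arm (not the α-methylated one) with the ligand setting the S centre (future C2 and C2'), and aqueous acid then unmasks the aldehyde.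

Step 3
Reactants: 6 2-[(1S)-2,2,4-trimethyl-5-oxocyclohex-3-en-1-yl]acetaldehyde; 7 isopropyltriphenylphosphonium iodide
Product: 9 (5S)-2,4,4-trimethyl-5-(3-methylbut-2-en-1-yl)cyclohex-2-en-1-one, via isopropylidenetriphenylphosphorane 8 (not isolated)
Conditions: 7, n-BuLi, THF, 0 °C; then 6 (1.0 equiv), −78 °C to 0 °C
Reagents that add atoms: none
Why: Wittig olefination with a non-stabilised ylide at low temperature should take the aldehyde far faster than the hindered conjugated ketone and builds the prenyl group, where no geometry is at stake.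

Step 4
Reactants: 9 (5S)-2,4,4-trimethyl-5-(3-methylbut-2-en-1-yl)cyclohex-2-en-1-one
Product: 10 (1R,5S)-2,4,4-trimethyl-5-(3-methylbut-2-en-1-yl)cyclohex-2-en-1-ol (cis)
Conditions: NaBH4, CeCl3·7H2O, MeOH, −78 °C to −20 °C
Reagents that add atoms: none
Why: Luche 1,2-reduction by axial hydride delivery to the half-chair with the C5 side chain equatorial should give the equatorial alcohol cis to the side chain, as in the carvone to cis-carveol case.

Step 5
Reactants: 10 (1R,5S)-2,4,4-trimethyl-5-(3-methylbut-2-en-1-yl)cyclohex-2-en-1-ol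
Product: 11 (1S,5S)-2,4,4-trimethyl-5-(3-methylbut-2-en-1-yl)cyclohex-2-en-1-yl pyridine-2-carboxylate (trans)
Conditions: pyridine-2-carboxylic acid, PPh3, DIAD, THF, 0 °C to rt
Reagents that add atoms: pyridine-2-carboxylic acid, OC(=O)c1ccccn1
Why: Mitsunobu esterification inverts the carbinol by SN2 displacement and installs in the same operation the picolinoxy leaving group needed for the later substitution.

Step 6
Reactants: 12 (2E)-3-methylpent-2-en-4-yn-1-ol
Product: 13 triethyl{[(2E)-3-methylpent-2-en-4-yn-1-yl]oxy}silane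
Conditions: Et3SiCl, imidazole, CH2Cl2, 0 °C
Reagents that add atoms: chlorotriethylsilane, CC[Si](Cl)(CC)CC
Why: Standard silylation of a primary alcohol, chosen so that the ether survives organometallic steps but falls to mild acid later.

Step 7
Reactants: 13 triethyl{[(2E)-3-methylpent-2-en-4-yn-1-yl]oxy}silane
Product: 15 triethyl{[(2E,4E)-5-iodo-3-methylpenta-2,4-dien-1-yl]oxy}silane, via dienylzirconocene chloride 14 (not isolated)
Conditions: Cp2Zr(H)Cl, THF, rt, dark; then I2, 0 °C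
Reagents that add atoms: iodine, II
Why: syn-Hydrozirconation of the terminal alkyne puts zirconium on the terminal carbon and iodinolysis proceeds with retention, so the new C=C should be E while the existing trisubstituted alkene is untouched.

Step 8
Reactants: 15 triethyl{[(2E,4E)-5-iodo-3-methylpenta-2,4-dien-1-yl]oxy}silane
Product: 17 [(1E,3E)-3-methyl-5-(triethylsilyloxy)penta-1,3-dien-1-yl]magnesium bromide (ethereal solution), via dienyllithium 16 (not isolated)
Conditions: t-BuLi (2.0 equiv), Et2O, −78 °C; then MgBr2·OEt2 (1.1 equiv), −78 °C to 0 °C; solution titrated, kept cold under argon and used the same day, one batch being divided between steps 9 and 16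
Reagents that add atoms: magnesium dibromide (used as its diethyl etherate), Br[Mg]Br
Why: Iodine–lithium exchange of an alkenyl iodide with two equivalents of t-BuLi is fast and stereoretentive at −78 °C, and transmetalation with MgBr2 should give the configurationally stable (1E,3E)-dienyl Grignard reagent, to which the triethylsilyl ether is inert.

Step 9
Reactants: 11 (1S,5S)-2,4,4-trimethyl-5-(3-methylbut-2-en-1-yl)cyclohex-2-en-1-yl pyridine-2-carboxylate; 17 [(1E,3E)-3-methyl-5-(triethylsilyloxy)penta-1,3-dien-1-yl]magnesium bromide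
Product: 18 triethyl{[(2E,4E)-3-methyl-5-[(1R,5S)-2,6,6-trimethyl-5-(3-methylbut-2-en-1-yl)cyclohex-2-en-1-yl]penta-2,4-dien-1-yl]oxy}silane
Conditions: 17 (2.5 equiv, Et2O solution), CuBr·SMe2 (0.5 equiv), THF, −78 °C; then 11, −78 °C to 0 °C
Reagents that add atoms: none
Why: Copper-mediated anti-SN2' substitution of an allylic picolinate by an alkenyl Grignard reagent places the dienyl group on the γ-carbon anti to the picolinoxy group, so the inverted carbinol relays its configuration to C6 of ring A (R, cis to the prenyl group at C2) while the double bond moves to C4=C5 and the E,E-dienyl geometry is kept.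

Step 10
Reactants: 18 triethyl{[(2E,4E)-3-methyl-5-[(1R,5S)-2,6,6-trimethyl-5-(3-methylbut-2-en-1-yl)cyclohex-2-en-1-yl]penta-2,4-dien-1-yl]oxy}silane
Product: 20 {(2E,4E)-3-methyl-5-[(1R,5S)-2,6,6-trimethyl-5-(3-methylbut-2-en-1-yl)cyclohex-2-en-1-yl]penta-2,4-dien-1-yl}triphenylphosphonium bromide, via dienol 19 (not isolated)
Conditions: PPh3·HBr (1.1 equiv), MeOH, 0 °C to rt
Reagents that add atoms: triphenylphosphine hydrobromide, [Br-].[PH+](c1ccccc1)(c1ccccc1)c1ccccc1
Why: Acidic methanolysis of the triethylsilyl ether followed by SN1-type substitution of the dienylic alcohol with PPh3·HBr is the standard preparation of C15-type carotenoid Wittig salts, and terminal capture of the pentadienyl cation keeps the E,E-diene.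

Step 11
Reactants: 6 2-[(1S)-2,2,4-trimethyl-5-oxocyclohex-3-en-1-yl]acetaldehyde; 21 ethyl 2-(triphenylphosphoranylidene)propanoate
Product: 22 ethyl (2E)-2-methyl-4-[(1S)-2,2,4-trimethyl-5-oxocyclohex-3-en-1-yl]but-2-enoate
Conditions: 21 (1.1 equiv), CH2Cl2, rt
Reagents that add atoms: none
Why: Wittig olefination with a stabilised ylide reacts only with the aldehyde and is E-selective, which fixes the geometry of the future hydroxylated side chain.

Step 12
Reactants: 22 ethyl (2E)-2-methyl-4-[(1S)-2,2,4-trimethyl-5-oxocyclohex-3-en-1-yl]but-2-enoate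
Product: 23 ethyl (2E)-4-[(1S,5R)-5-hydroxy-2,2,4-trimethylcyclohex-3-en-1-yl]-2-methylbut-2-enoate (cis)
Conditions: NaBH4, CeCl3·7H2O, MeOH, −78 °C to −20 °C
Reagents that add atoms: none
Why: Luche reduction as in step 4 should give the cis allylic alcohol by axial hydride delivery and leaves the unsaturated ester alone.

Step 13
Reactants: 23 ethyl (2E)-4-[(1S,5R)-5-hydroxy-2,2,4-trimethylcyclohex-3-en-1-yl]-2-methylbut-2-enoate
Product: 24 (1R,5S)-5-[(2E)-4-hydroxy-3-methylbut-2-en-1-yl]-2,4,4-trimethylcyclohex-2-en-1-ol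
Conditions: i-Bu2AlH (3.3 equiv), CH2Cl2, −78 °C; aqueous potassium sodium tartrate (KNaC4H4O6) work-up
Reagents that add atoms: none
Why: i-Bu2AlH reduces the α,β-unsaturated ester cleanly in the 1,2-sense to the allylic alcohol with retention of the E geometry.

Step 14
Reactants: 24 (1R,5S)-5-[(2E)-4-hydroxy-3-methylbut-2-en-1-yl]-2,4,4-trimethylcyclohex-2-en-1-ol
Product: 25 (1R,5S)-5-[(2E)-4-{[tert-butyl(diphenyl)silyl]oxy}-3-methylbut-2-en-1-yl]-2,4,4-trimethylcyclohex-2-en-1-ol
Conditions: t-BuPh2SiCl (1.05 equiv), imidazole, CH2Cl2, −20 °C to 0 °C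
Reagents that add atoms: tert-butyl(chloro)diphenylsilane, CC(C)(C)[Si](Cl)(c1ccccc1)c1ccccc1
Why: The bulky silyl chloride should take the primary allylic hydroxyl selectively over the hindered secondary ring hydroxyl.

Step 15
Reactants: 25 (1R,5S)-5-[(2E)-4-{[tert-butyl(diphenyl)silyl]oxy}-3-methylbut-2-en-1-yl]-2,4,4-trimethylcyclohex-2-en-1-ol
Product: 26 (1R,5S)-5-[(2E)-4-{[tert-butyl(diphenyl)silyl]oxy}-3-methylbut-2-en-1-yl]-2,4,4-trimethylcyclohex-2-en-1-yl pyridine-2-carboxylate (cis)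
Conditions: pyridine-2-carboxylic acid, DCC, DMAP (cat.), CH2Cl2, rt
Reagents that add atoms: pyridine-2-carboxylic acid, OC(=O)c1ccccn1
Why: Steglich esterification acylates the carbinol with retention, so the picolinoxy group stays cis to the side chain.

Step 16
Reactants: 26 (1R,5S)-5-[(2E)-4-{[tert-butyl(diphenyl)silyl]oxy}-3-methylbut-2-en-1-yl]-2,4,4-trimethylcyclohex-2-en-1-yl pyridine-2-carboxylate; 17 [(1E,3E)-3-methyl-5-(triethylsilyloxy)penta-1,3-dien-1-yl]magnesium bromide
Product: 27 (2E,4E)-5-[(1S,5R)-5-{(2E)-4-[(tert-butyldiphenylsilyl)oxy]-3-methylbut-2-en-1-yl}-2,6,6-trimethylcyclohex-2-en-1-yl]-3-methylpenta-2,4-dien-1-yl triethylsilyl ether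
Conditions: 17 (2.5 equiv, Et2O solution), CuBr·SMe2 (0.5 equiv), THF, −78 °C; then 26, −78 °C to 0 °C
Reagents that add atoms: none
Why: Grignard reagent 17 transmetalates to an alkenylcopper species (monovalent copper) which, with the picolinoxy group activated by chelation of magnesium between the pyridine nitrogen and the carbonyl oxygen, adds oxidatively to the C5'=C6' double bond of 26 on the face opposite to the C4'–O bond to give a σ-allyl intermediate (trivalent copper) at C6', and reductive elimination then forms C6'–C7' with retention of the E,E-dienyl geometry while the ring double bond moves to C4'=C5'. The closest known reaction type is the copper-mediated anti-SN2' substitution of secondary allylic picolinates, and of cis-5-alkylcyclohex-2-enyl carboxylates, by aryl and alkenyl Grignard reagents with 1,3-chirality transfer. No ring is closed. The one new stereocentre, C6', is controlled by the configuration of C4' (anti displacement), which the Luche reduction had set cis to the C2' side chain, so C7' should enter trans to that chain (6'S with 2'R). The step needs γ- over α-substitution and over acyl attack, and anti over syn delivery: the chelating, electron-poor picolinate serves the first two and the stereoelectronics of the SN2' pathway the third, while both silyl ethers and the isolated trisubstituted alkenes are inert to the reagent.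

Step 17
Reactants: 27 (2E,4E)-5-[(1S,5R)-5-{(2E)-4-[(tert-butyldiphenylsilyl)oxy]-3-methylbut-2-en-1-yl}-2,6,6-trimethylcyclohex-2-en-1-yl]-3-methylpenta-2,4-dien-1-yl triethylsilyl ether
Product: 29 {(2E,4E)-5-[(1S,5R)-5-{(2E)-4-[(tert-butyldiphenylsilyl)oxy]-3-methylbut-2-en-1-yl}-2,6,6-trimethylcyclohex-2-en-1-yl]-3-methylpenta-2,4-dien-1-yl}triphenylphosphonium bromide, via dienol 28 (not isolated)
Conditions: PPh3·HBr (1.1 equiv), MeOH/CH2Cl2, 0 °C to rt
Reagents that add atoms: triphenylphosphine hydrobromide, [Br-].[PH+](c1ccccc1)(c1ccccc1)c1ccccc1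
Why: As in step 10, the triethylsilyl ether is methanolysed and the dienylic alcohol converted to the phosphonium salt, while the far more acid-stable tert-butyldiphenylsilyl ether on the non-conjugated side chain should survive.

Step 18
Reactants: 20 {(2E,4E)-3-methyl-5-[(1R,5S)-2,6,6-trimethyl-5-(3-methylbut-2-en-1-yl)cyclohex-2-en-1-yl]penta-2,4-dien-1-yl}triphenylphosphonium bromide; 30 (2E,4E,6E)-2,7-dimethylocta-2,4,6-trienedial
Product: 32 (2E,4E,6E,8E,10E,12E)-2,7,11-trimethyl-13-[(1R,5S)-2,6,6-trimethyl-5-(3-methylbut-2-en-1-yl)cyclohex-2-en-1-yl]trideca-2,4,6,8,10,12-hexaenal, via ring A ylide 31 (not isolated)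
Conditions: 30 (3 equiv), NaOMe, MeOH/CH2Cl2, 0 °C to rt, slow addition of 20; then reflux in heptane (E/Z equilibration)
Reagents that add atoms: none
Why: Wittig olefination of the dialdehyde used in excess should stop at mono-condensation, and the E/Z mixture at the new C11=C12 bond is equilibrated thermally to the all-E polyene as is usual in C15 + C10 carotenoid assembly.

Step 19
Reactants: 32 (2E,4E,6E,8E,10E,12E)-2,7,11-trimethyl-13-[(1R,5S)-2,6,6-trimethyl-5-(3-methylbut-2-en-1-yl)cyclohex-2-en-1-yl]trideca-2,4,6,8,10,12-hexaenal; 29 {(2E,4E)-5-[(1S,5R)-5-{(2E)-4-[(tert-butyldiphenylsilyl)oxy]-3-methylbut-2-en-1-yl}-2,6,6-trimethylcyclohex-2-en-1-yl]-3-methylpenta-2,4-dien-1-yl}triphenylphosphonium bromide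
Product: 34 (2S,6R,2'R,6'S)-2'-[(2E)-4-{[tert-butyl(diphenyl)silyl]oxy}-3-methylbut-2-en-1-yl]-2-(3-methylbut-2-en-1-yl)-ε,ε-carotene, via ring B ylide 33 (not isolated)
Conditions: NaOMe, MeOH/CH2Cl2, rt; then reflux in heptane (isomerisation to all-E), crystallisation
Reagents that add atoms: none
Why: The second Wittig olefination forms C11'=C12' and completes the C50 polyene, with thermal equilibration and crystallisation expected to give the all-E isomer, and the doubly allylic C6–H and C6'–H bonds should not epimerise under methoxide at room temperature.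

Step 20
Reactants: 34 (2S,6R,2'R,6'S)-2'-[(2E)-4-{[tert-butyl(diphenyl)silyl]oxy}-3-methylbut-2-en-1-yl]-2-(3-methylbut-2-en-1-yl)-ε,ε-carotene
Product: 35 (2S,6R,2'R,6'S)-2'-[(2E)-4-hydroxy-3-methylbut-2-en-1-yl]-2-(3-methylbut-2-en-1-yl)-ε,ε-carotene (target)
Conditions: Bu4NF, THF, 0 °C to rt, exclusion of light and air
Reagents that add atoms: none
Why: Fluoride cleavage of the silyl ether releases the primary allylic alcohol under conditions the polyene tolerates.

**Compound list**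

1 | 2,4,4-trimethylcyclohex-2-en-1-one | CC1=CC(C)(C)CCC1=O | starting material
2 | 2,4,4-trimethylcyclohexa-2,5-dien-1-one | CC1=CC(C)(C)C=CC1=O | intermediate
3 | (1,3-dioxolan-2-ylmethyl)magnesium bromide | Br[Mg]CC1OCCO1 | starting material
4 | bis(1,3-dioxolan-2-ylmethyl)zinc | C1COC(C[Zn]CC2OCCO2)O1 | intermediate
5 | (5S)-5-(1,3-dioxolan-2-ylmethyl)-2,4,4-trimethylcyclohex-2-en-1-one | O=C1C[C@H](CC2OCCO2)C(C)(C)C=C1C | intermediate
6 | 2-[(1S)-2,2,4-trimethyl-5-oxocyclohex-3-en-1-yl]acetaldehyde | O=C1C[C@H](CC=O)C(C)(C)C=C1C | intermediate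
7 | isopropyltriphenylphosphonium iodide | CC(C)[P+](c1ccccc1)(c1ccccc1)c1ccccc1.[I-] | starting material
8 | isopropylidenetriphenylphosphorane | CC(C)=P(c1ccccc1)(c1ccccc1)c1ccccc1 | intermediate
9 | (5S)-2,4,4-trimethyl-5-(3-methylbut-2-en-1-yl)cyclohex-2-en-1-one | O=C1C[C@H](CC=C(C)C)C(C)(C)C=C1C | intermediate
10 | (1R,5S)-2,4,4-trimethyl-5-(3-methylbut-2-en-1-yl)cyclohex-2-en-1-ol | O[C@@H]1C[C@H](CC=C(C)C)C(C)(C)C=C1C | intermediate
11 | (1S,5S)-2,4,4-trimethyl-5-(3-methylbut-2-en-1-yl)cyclohex-2-en-1-yl pyridine-2-carboxylate | O=C(O[C@H]1C[C@H](CC=C(C)C)C(C)(C)C=C1C)c2ccccn2 | intermediate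
12 | (2E)-3-methylpent-2-en-4-yn-1-ol | C#C/C(C)=C/CO | starting material
13 | triethyl{[(2E)-3-methylpent-2-en-4-yn-1-yl]oxy}silane | C#C/C(C)=C/CO[Si](CC)(CC)CC | intermediate
14 | chlorobis(cyclopentadienyl)[(1E,3E)-3-methyl-5-(triethylsilyloxy)penta-1,3-dien-1-yl]zirconium | Cl[Zr](/C=C/C(C)=C/CO[Si](CC)(CC)CC)(C1C=CC=C1)C1C=CC=C1 | intermediate
15 | triethyl{[(2E,4E)-5-iodo-3-methylpenta-2,4-dien-1-yl]oxy}silane | I/C=C/C(C)=C/CO[Si](CC)(CC)CC | intermediate
16 | [(1E,3E)-3-methyl-5-(triethylsilyloxy)penta-1,3-dien-1-yl]lithium | [Li]/C=C/C(C)=C/CO[Si](CC)(CC)CC | intermediate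
17 | [(1E,3E)-3-methyl-5-(triethylsilyloxy)penta-1,3-dien-1-yl]magnesium bromide | Br[Mg]/C=C/C(C)=C/CO[Si](CC)(CC)CC | intermediate
18 | triethyl{[(2E,4E)-3-methyl-5-[(1R,5S)-2,6,6-trimethyl-5-(3-methylbut-2-en-1-yl)cyclohex-2-en-1-yl]penta-2,4-dien-1-yl]oxy}silane | CC(C)=CC[C@H]1CC=C(C)[C@@H](/C=C/C(C)=C/CO[Si](CC)(CC)CC)C1(C)C | intermediate
19 | (2E,4E)-3-methyl-5-[(1R,5S)-2,6,6-trimethyl-5-(3-methylbut-2-en-1-yl)cyclohex-2-en-1-yl]penta-2,4-dien-1-ol | CC(C)=CC[C@H]1CC=C(C)[C@@H](/C=C/C(C)=C/CO)C1(C)C | intermediate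
20 | {(2E,4E)-3-methyl-5-[(1R,5S)-2,6,6-trimethyl-5-(3-methylbut-2-en-1-yl)cyclohex-2-en-1-yl]penta-2,4-dien-1-yl}triphenylphosphonium bromide | CC(C)=CC[C@H]1CC=C(C)[C@@H](/C=C/C(C)=C/C[P+](c2ccccc2)(c2ccccc2)c2ccccc2)C1(C)C.[Br-] | intermediate
21 | ethyl 2-(triphenylphosphoranylidene)propanoate | CCOC(=O)C(C)=P(c1ccccc1)(c1ccccc1)c1ccccc1 | starting material
22 | ethyl (2E)-2-methyl-4-[(1S)-2,2,4-trimethyl-5-oxocyclohex-3-en-1-yl]but-2-enoate | CCOC(=O)/C(C)=C/C[C@H]1CC(=O)C(C)=CC1(C)C | intermediate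
23 | ethyl (2E)-4-[(1S,5R)-5-hydroxy-2,2,4-trimethylcyclohex-3-en-1-yl]-2-methylbut-2-enoate | CCOC(=O)/C(C)=C/C[C@H]1C[C@@H](O)C(C)=CC1(C)C | intermediate
24 | (1R,5S)-5-[(2E)-4-hydroxy-3-methylbut-2-en-1-yl]-2,4,4-trimethylcyclohex-2-en-1-ol | OC/C(C)=C/C[C@H]1C[C@@H](O)C(C)=CC1(C)C | intermediate
25 | (1R,5S)-5-[(2E)-4-{[tert-butyl(diphenyl)silyl]oxy}-3-methylbut-2-en-1-yl]-2,4,4-trimethylcyclohex-2-en-1-ol | CC(C)(C)[Si](c1ccccc1)(c1ccccc1)OC/C(C)=C/C[C@H]1C[C@@H](O)C(C)=CC1(C)C | intermediate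
26 | (1R,5S)-5-[(2E)-4-{[tert-butyl(diphenyl)silyl]oxy}-3-methylbut-2-en-1-yl]-2,4,4-trimethylcyclohex-2-en-1-yl pyridine-2-carboxylate | CC(C)(C)[Si](c1ccccc1)(c1ccccc1)OC/C(C)=C/C[C@H]1C[C@@H](OC(=O)c2ccccn2)C(C)=CC1(C)C | intermediate
27 | (2E,4E)-5-[(1S,5R)-5-{(2E)-4-[(tert-butyldiphenylsilyl)oxy]-3-methylbut-2-en-1-yl}-2,6,6-trimethylcyclohex-2-en-1-yl]-3-methylpenta-2,4-dien-1-yl triethylsilyl ether | CC(C)(C)[Si](c1ccccc1)(c1ccccc1)OC/C(C)=C/C[C@H]1CC=C(C)[C@H](/C=C/C(C)=C/CO[Si](CC)(CC)CC)C1(C)C | intermediate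
28 | (2E,4E)-5-[(1S,5R)-5-{(2E)-4-[(tert-butyldiphenylsilyl)oxy]-3-methylbut-2-en-1-yl}-2,6,6-trimethylcyclohex-2-en-1-yl]-3-methylpenta-2,4-dien-1-ol | CC(C)(C)[Si](c1ccccc1)(c1ccccc1)OC/C(C)=C/C[C@H]1CC=C(C)[C@H](/C=C/C(C)=C/CO)C1(C)C | intermediate
29 | {(2E,4E)-5-[(1S,5R)-5-{(2E)-4-[(tert-butyldiphenylsilyl)oxy]-3-methylbut-2-en-1-yl}-2,6,6-trimethylcyclohex-2-en-1-yl]-3-methylpenta-2,4-dien-1-yl}triphenylphosphonium bromide | CC(C)(C)[Si](c1ccccc1)(c1ccccc1)OC/C(C)=C/C[C@H]1CC=C(C)[C@H](/C=C/C(C)=C/C[P+](c2ccccc2)(c2ccccc2)c2ccccc2)C1(C)C.[Br-] | intermediate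
30 | (2E,4E,6E)-2,7-dimethylocta-2,4,6-trienedial | O=C/C(C)=C/C=C/C=C(C)/C=O | starting material
31 | ring A ylide, {(2E,4E)-3-methyl-5-[(1R,5S)-2,6,6-trimethyl-5-(3-methylbut-2-en-1-yl)cyclohex-2-en-1-yl]penta-2,4-dien-1-ylidene}triphenylphosphorane | CC(C)=CC[C@H]1CC=C(C)[C@@H](/C=C/C(C)=C/C=P(c2ccccc2)(c2ccccc2)c2ccccc2)C1(C)C | intermediate
32 | (2E,4E,6E,8E,10E,12E)-2,7,11-trimethyl-13-[(1R,5S)-2,6,6-trimethyl-5-(3-methylbut-2-en-1-yl)cyclohex-2-en-1-yl]trideca-2,4,6,8,10,12-hexaenal | CC(C)=CC[C@H]1CC=C(C)[C@@H](/C=C/C(C)=C/C=C/C(C)=C/C=C/C=C(C)/C=O)C1(C)C | intermediate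
33 | ring B ylide, {(2E,4E)-5-[(1S,5R)-5-{(2E)-4-[(tert-butyldiphenylsilyl)oxy]-3-methylbut-2-en-1-yl}-2,6,6-trimethylcyclohex-2-en-1-yl]-3-methylpenta-2,4-dien-1-ylidene}triphenylphosphorane | CC(C)(C)[Si](c1ccccc1)(c1ccccc1)OC/C(C)=C/C[C@H]1CC=C(C)[C@H](/C=C/C(C)=C/C=P(c2ccccc2)(c2ccccc2)c2ccccc2)C1(C)C | intermediate
34 | (2S,6R,2'R,6'S)-2'-[(2E)-4-{[tert-butyl(diphenyl)silyl]oxy}-3-methylbut-2-en-1-yl]-2-(3-methylbut-2-en-1-yl)-ε,ε-carotene | CC(C)=CC[C@H]1CC=C(C)[C@@H](/C=C/C(C)=C/C=C/C(C)=C/C=C/C=C(C)/C=C/C=C(C)/C=C/[C@H]2C(C)=CC[C@H](C/C=C(\C)CO[Si](c3ccccc3)(c3ccccc3)C(C)(C)C)C2(C)C)C1(C)C | intermediate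
35 | (2S,6R,2'R,6'S)-2'-[(2E)-4-hydroxy-3-methylbut-2-en-1-yl]-2-(3-methylbut-2-en-1-yl)-ε,ε-carotene, all-E (CNP0304855.1) | CC(C)=CC[C@H]1CC=C(C)[C@@H](/C=C/C(C)=C/C=C/C(C)=C/C=C/C=C(C)/C=C/C=C(C)/C=C/[C@H]2C(C)=CC[C@H](C/C=C(\C)CO)C2(C)C)C1(C)C | target

**Totals and risks**

Total step count: 20. Longest linear sequence: 11 steps (1, 2, 11, 12, 13, 14, 15, 16, 17, 19, 20).

Steps most likely to fail:

1. Step 16. The γ-attack has to occur at C6', which is flanked by the quaternary C1'. If it is slow, attack of the Grignard reagent on the ester carbonyl or α-substitution may take over, and the 1,3-chirality transfer may erode.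
 Fallback (intramolecular suprafacial delivery in place of intermolecular anti substitution): it sets out from 25. Mitsunobu reaction with 4-nitrobenzoic acid (PPh3, DIAD) should give the inverted ester (1S,5S)-5-[(2E)-4-{[tert-butyl(diphenyl)silyl]oxy}-3-methylbut-2-en-1-yl]-2,4,4-trimethylcyclohex-2-en-1-yl 4-nitrobenzoate F1. Methanolysis (K2CO3, MeOH) gives the trans alcohol F2. KH and Bu3SnCH2I give the tributylstannylmethyl ether F3. n-BuLi (THF, −78 °C) triggers tin–lithium exchange and a [2,3]-Wittig–Still rearrangement that delivers CH2OH to C6' on the face of the C4'–O bond, giving the ring B homoallylic alcohol F4 with the C4'=C5' double bond in place. Dess–Martin oxidation gives the aldehyde F5. Horner–Wadsworth–Emmons reaction with triethyl 3-methyl-4-phosphonocrotonate (LiN(SiMe3)2, THF, −78 °C) gives the ethyl (2E,4E)-dienoate F6, and i-Bu2AlH reduction comes back to the route at dienol 28, which is then treated as in step 17.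

2. Step 2. The β-alkoxy zinc reagent may decompose by β-elimination, or transfer its group with poor facial selectivity or poor discrimination between the two enone arms.
 Fallback (alkenyl transfer from boron with rhodium in place of alkyl transfer from zinc): it sets out from 2. Rhodium-catalysed asymmetric 1,4-addition of potassium vinyltrifluoroborate ([RhCl(cod)]2, BINAP enantiomer chosen for the 5R adduct, aqueous toluene, heat) should give (5R)-5-ethenyl-2,4,4-trimethylcyclohex-2-en-1-one F7. 9-BBN in excess followed by NaOH/H2O2 hydroborates the vinyl group and reduces the enone carbonyl, giving (5S)-5-(2-hydroxyethyl)-2,4,4-trimethylcyclohex-2-en-1-ol F8 as a mixture of carbinol epimers. Dess–Martin oxidation of both hydroxyl groups comes back to the route at 6.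

3. Step 9. The same hindered γ-substitution must here take place on the ring face that also carries the C2 prenyl group, and it depends on a Mitsunobu inversion (step 5) that may partly proceed with allylic transposition or elimination.
 Fallback (no inversion and no intermolecular substitution): it sets out from the cis alcohol 10. KH and Bu3SnCH2I give tributyl({[(1R,5S)-2,4,4-trimethyl-5-(3-methylbut-2-en-1-yl)cyclohex-2-en-1-yl]oxy}methyl)stannane F9. n-BuLi (THF, −78 °C) effects the suprafacial [2,3]-Wittig–Still rearrangement to [(1R,5S)-2,6,6-trimethyl-5-(3-methylbut-2-en-1-yl)cyclohex-2-en-1-yl]methanol F10, with CH2OH cis to the prenyl group. Dess–Martin oxidation gives (1R,5S)-2,6,6-trimethyl-5-(3-methylbut-2-en-1-yl)cyclohex-2-ene-1-carbaldehyde F11. Horner–Wadsworth–Emmons reaction with triethyl 3-methyl-4-phosphonocrotonate gives ethyl (2E,4E)-3-methyl-5-[(1R,5S)-2,6,6-trimethyl-5-(3-methylbut-2-en-1-yl)cyclohex-2-en-1-yl]penta-2,4-dienoate F12, and i-Bu2AlH reduction comes back to the route at dienol 19, which is then treated as in step 10.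

Further compounds
F1 | step 16 | (1S,5S)-5-[(2E)-4-{[tert-butyl(diphenyl)silyl]oxy}-3-methylbut-2-en-1-yl]-2,4,4-trimethylcyclohex-2-en-1-yl 4-nitrobenzoate | CC(C)(C)[Si](c1ccccc1)(c1ccccc1)OC/C(C)=C/C[C@H]1C[C@H](OC(=O)c2ccc(cc2)[N+](=O)[O-])C(C)=CC1(C)C
F2 | step 16 | (1S,5S)-5-[(2E)-4-{[tert-butyl(diphenyl)silyl]oxy}-3-methylbut-2-en-1-yl]-2,4,4-trimethylcyclohex-2-en-1-ol | CC(C)(C)[Si](c1ccccc1)(c1ccccc1)OC/C(C)=C/C[C@H]1C[C@H](O)C(C)=CC1(C)C
F3 | step 16 | tributyl({[(1S,5S)-5-[(2E)-4-{[tert-butyl(diphenyl)silyl]oxy}-3-methylbut-2-en-1-yl]-2,4,4-trimethylcyclohex-2-en-1-yl]oxy}methyl)stannane | CC(C)(C)[Si](c1ccccc1)(c1ccccc1)OC/C(C)=C/C[C@H]1C[C@H](OC[Sn](CCCC)(CCCC)CCCC)C(C)=CC1(C)C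
F4 | step 16 | [(1S,5R)-5-{(2E)-4-[(tert-butyldiphenylsilyl)oxy]-3-methylbut-2-en-1-yl}-2,6,6-trimethylcyclohex-2-en-1-yl]methanol | CC(C)(C)[Si](c1ccccc1)(c1ccccc1)OC/C(C)=C/C[C@H]1CC=C(C)[C@H](CO)C1(C)C
F5 | step 16 | (1S,5R)-5-{(2E)-4-[(tert-butyldiphenylsilyl)oxy]-3-methylbut-2-en-1-yl}-2,6,6-trimethylcyclohex-2-ene-1-carbaldehyde | CC(C)(C)[Si](c1ccccc1)(c1ccccc1)OC/C(C)=C/C[C@H]1CC=C(C)[C@H](C=O)C1(C)C
F6 | step 16 | ethyl (2E,4E)-5-[(1S,5R)-5-{(2E)-4-[(tert-butyldiphenylsilyl)oxy]-3-methylbut-2-en-1-yl}-2,6,6-trimethylcyclohex-2-en-1-yl]-3-methylpenta-2,4-dienoate | CC(C)(C)[Si](c1ccccc1)(c1ccccc1)OC/C(C)=C/C[C@H]1CC=C(C)[C@H](/C=C/C(C)=C/C(=O)OCC)C1(C)C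
F7 | step 2 | (5R)-5-ethenyl-2,4,4-trimethylcyclohex-2-en-1-one | O=C1C[C@H](C=C)C(C)(C)C=C1C
F8 | step 2 | (5S)-5-(2-hydroxyethyl)-2,4,4-trimethylcyclohex-2-en-1-ol (carbinol epimers) | OCC[C@H]1CC(O)C(C)=CC1(C)C
F9 | step 9 | tributyl({[(1R,5S)-2,4,4-trimethyl-5-(3-methylbut-2-en-1-yl)cyclohex-2-en-1-yl]oxy}methyl)stannane | CCCC[Sn](CCCC)(CCCC)CO[C@@H]1C[C@H](CC=C(C)C)C(C)(C)C=C1C
F10 | step 9 | [(1R,5S)-2,6,6-trimethyl-5-(3-methylbut-2-en-1-yl)cyclohex-2-en-1-yl]methanol | CC(C)=CC[C@H]1CC=C(C)[C@@H](CO)C1(C)C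
F11 | step 9 | (1R,5S)-2,6,6-trimethyl-5-(3-methylbut-2-en-1-yl)cyclohex-2-ene-1-carbaldehyde | CC(C)=CC[C@H]1CC=C(C)[C@@H](C=O)C1(C)C
F12 | step 9 | ethyl (2E,4E)-3-methyl-5-[(1R,5S)-2,6,6-trimethyl-5-(3-methylbut-2-en-1-yl)cyclohex-2-en-1-yl]penta-2,4-dienoate | CC(C)=CC[C@H]1CC=C(C)[C@@H](/C=C/C(C)=C/C(=O)OCC)C1(C)C
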